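**Retrosynthetic overview**
- The flavonol ring is made last: Algar–Flynn–Oyamada oxidation of a 2'-hydroxychalcone, itself from the aldehyde on the pyrogallol ring and 4-(benzyloxy)-2-hydroxyacetophenone.
- Feature used: in the flavan pyran ring (ring C), C3 is a lone oxygenated carbon between the aryl-bearing C2 and C4. Removing C3 leaves the C2=C3 bond of a 2,3-diarylbenzofuran, so C3 is put in as chloro(methoxy)carbene, forming C2–C3 and C3–C4 and enlarging the furan to a 3-methoxyflavylium.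
- Stereochemistry: flavylium → chroman-3-one; transfer-hydrogenation dynamic kinetic resolution fixes C2; elimination and hydroboration then place the C3 oxygen trans to both aryl groups (2R,3S,4S).
- The diarylbenzofuran comes from Sonogashira coupling/cyclisation, C3 bromination and Suzuki coupling with the pyrogallol-ring boronate.
- Ring order: furan ring → expanded to the flavan pyran ring → flavonol pyranone ring.

Key step: step 11

Assumption: the transfer hydrogenation of the chroman-3-one is taken to follow the usual cis sense (hydride anti to the α-aryl groups), so its C3 configuration is not the target's and is corrected afterwards; the catalyst antipode is assigned by the CH/π model and would be exchanged if induction ran the other way.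

**Step 1**
Reactants: 1 3-(benzyloxy)phenol
Product: 2 5-(benzyloxy)-2-iodophenol
Conditions: I2, NaHCO3, THF/H2O, 0 °C
Reagents that add atoms: iodine II
Why: Electrophilic iodination of the phenoxide should occur ortho to the hydroxyl and para to the benzyloxy group, the doubly activated and less hindered position.

**Step 2**
Reactants: 3 3,4-bis(benzyloxy)benzaldehyde
Product: 4 1,2-bis(benzyloxy)-4-ethynylbenzene
Conditions: dimethyl (1-diazo-2-oxopropyl)phosphonate, K2CO3, MeOH, 0 °C → rt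
Reagents that add atoms: dimethyl (1-diazo-2-oxopropyl)phosphonate COP(=O)(OC)C(=[N+]=[N-])C(C)=O
Why: Seyferth–Gilbert homologation with the Ohira–Bestmann reagent turns a non-enolisable aryl aldehyde into the terminal alkyne in one step.

**Step 3**
Reactants: 2 5-(benzyloxy)-2-iodophenol; 4 1,2-bis(benzyloxy)-4-ethynylbenzene
Product: 6 6-(benzyloxy)-2-[3,4-bis(benzyloxy)phenyl]-1-benzofuran, via alkynylphenol 5 (not isolated)
Conditions: PdCl2(PPh3)2 (cat.), CuI (cat.), Et3N, DMF, rt → 70 °C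
Reagents that add atoms: none
Why: Sonogashira coupling followed by copper/base-promoted 5-endo-dig cyclisation of the o-alkynylphenol closes the furan ring in the same flask.

**Step 4**
Reactants: 6 6-(benzyloxy)-2-[3,4-bis(benzyloxy)phenyl]-1-benzofuran
Product: 7 6-(benzyloxy)-2-[3,4-bis(benzyloxy)phenyl]-3-bromo-1-benzofuran
Conditions: NBS, CH2Cl2, 0 °C, dark
Reagents that add atoms: N-bromosuccinimide O=C1CCC(=O)N1Br
Why: Electrophilic bromination should go to C3, the enol-ether β-carbon and most nucleophilic position of a 2-arylbenzofuran.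

**Step 5**
Reactants: 8 3,4,5-tris(benzyloxy)benzaldehyde
Product: 9 3,4,5-tris(benzyloxy)-2-bromobenzaldehyde
Conditions: NBS, MeCN, rt, dark
Reagents that add atoms: N-bromosuccinimide O=C1CCC(=O)N1Br
Why: Electrophilic aromatic bromination can only take one of the two equivalent free positions, ortho to the formyl group and para to a benzyloxy group.

**Step 6**
Reactants: 9 3,4,5-tris(benzyloxy)-2-bromobenzaldehyde
Product: 10 [3,4,5-tris(benzyloxy)-2-bromophenyl]methanol
Conditions: NaBH4, THF/MeOH, 0 °C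
Reagents that add atoms: none
Why: Borohydride reduction of the aldehyde leaves the aryl bromide and benzyl ethers untouched.

**Step 7**
Reactants: 10 [3,4,5-tris(benzyloxy)-2-bromophenyl]methanol
Product: 11 {[3,4,5-tris(benzyloxy)-2-bromobenzyl]oxy}(tert-butyl)diphenylsilane
Conditions: TBDPSCl, imidazole, DMF, rt
Reagents that add atoms: tert-butyl(chloro)diphenylsilane CC(C)(C)[Si](Cl)(c1ccccc1)c1ccccc1
Why: Silylation masks the future aldehyde carbon as a primary TBDPS ether, chosen because it should survive the aqueous acid of step 12 and offers no O–H bond to the carbene.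

**Step 8**
Reactants: 11 {[3,4,5-tris(benzyloxy)-2-bromobenzyl]oxy}(tert-butyl)diphenylsilane
Product: 12 2-[2,3,4-tris(benzyloxy)-6-({[tert-butyl(diphenyl)silyl]oxy}methyl)phenyl]-4,4,5,5-tetramethyl-1,3,2-dioxaborolane
Conditions: B2pin2, Pd(OAc)2 (cat.), SPhos, KOAc, 1,4-dioxane, 90 °C
Reagents that add atoms: bis(pinacolato)diboron CC1(C)OB(OC1(C)C)B1OC(C)(C)C(C)(C)O1
Why: Miyaura borylation with a bulky biarylphosphine ligand is suited to a di-ortho-substituted, electron-rich aryl bromide.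

**Step 9**
Reactants: 7 6-(benzyloxy)-2-[3,4-bis(benzyloxy)phenyl]-3-bromo-1-benzofuran; 12 the aryl pinacol boronate
Product: 13 6-(benzyloxy)-2-[3,4-bis(benzyloxy)phenyl]-3-[2,3,4-tris(benzyloxy)-6-({[tert-butyl(diphenyl)silyl]oxy}methyl)phenyl]-1-benzofuran
Conditions: Pd(OAc)2 (cat.), SPhos, K3PO4, toluene/H2O, 90 °C
Reagents that add atoms: none
Why: Suzuki–Miyaura coupling with SPhos makes the hindered C3–aryl bond on the flat heteroarene, before the ring carbon that will become C4 is sp3.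

**Step 10**
Reactants: 14 O-methylisourea hydrogen sulfate
Product: 15 3-chloro-3-methoxy-3H-diazirine
Conditions: aq. NaOCl/NaOH, LiCl, DMSO/pentane, 20–25 °C; kept as a cold pentane solution
Reagents that add atoms: sodium hypochlorite [Na+].[O-]Cl
Why: Graham oxidation of an amidine-type salt with hypochlorite is the standard route to 3-halodiazirines; the product is not isolated neat.

**Step 11**
Reactants: 13 the 2,3-diarylbenzofuran; 15 3-chloro-3-methoxy-3H-diazirine
Product: 18 7-(benzyloxy)-2-[3,4-bis(benzyloxy)phenyl]-3-methoxy-4-[2,3,4-tris(benzyloxy)-6-({[tert-butyl(diphenyl)silyl]oxy}methyl)phenyl]chromenylium chloride, via chloro(methoxy)carbene 16 (not isolated), via chloromethoxycyclopropane 17 (not isolated)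
Conditions: 15 (excess, cold pentane solution added in portions), ClCH2CH2Cl, 4 Å MS, 40 °C, dark; precipitation with hexane
Reagents that add atoms: none
Why: Proposed new method: thermal loss of N2 from 15 gives the singlet ambiphilic carbene 16, which should add across the furan C2=C3 bond of 13, an enol-ether-like π bond and the least aromatic, most electron-rich one in the molecule, to give cyclopropane 17. Methoxy-assisted ionisation of the C–Cl bond then triggers the two-electron disrotatory opening of the cyclopropyl cation; this can only cleave the former C2–C3 ring-fusion bond, so the six-membered pyrylium ring arises by ring expansion (electrocyclic opening, not a cyclisation), driven by strain release and the gain of benzopyrylium aromaticity. The closest known reaction types are the Ciamician–Dennstedt ring expansion of indoles, pyrroles and benzofurans by halocarbenes and the chlorodiazirine-based single-carbon insertion into indoles. No stereocentre is formed. The step needs site selectivity for the furan π bond over the benzyloxy-arenes and over O–H insertion: benzene rings are inert to this stabilised carbene and no O–H group is present. Because the oxygen-stabilised cyclopropyl cation can form from either epimer at the carbene carbon of 17, both cyclopropane diastereomers should converge on 18.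

**Step 12**
Reactants: 18 the 3-methoxyflavylium chloride
Product: 20 (±)-7-(benzyloxy)-2-[3,4-bis(benzyloxy)phenyl]-4-[2,3,4-tris(benzyloxy)-6-({[tert-butyl(diphenyl)silyl]oxy}methyl)phenyl]chroman-3-one (equilibrating 2,4-cis/trans mixture), via 3-methoxy-2H-chromene 19 (not isolated)
Conditions: NaBH4, THF/MeOH, −20 °C; then 2 M aq. HCl, THF, 40 °C
Reagents that add atoms: water O
Why: Hydride addition to the pyrylium should occur at C2 because C4 is shielded by the di-ortho-substituted aryl group, and acid hydrolysis of the resulting methyl enol ether (C4 protonation, oxocarbenium, loss of methanol) gives the ketone, whose two labile α-stereocentres need no control here.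

**Step 13**
Reactants: 20 the racemic chroman-3-one
Product: 21 (2R,3R,4S)-7-(benzyloxy)-2-[3,4-bis(benzyloxy)phenyl]-4-[2,3,4-tris(benzyloxy)-6-({[tert-butyl(diphenyl)silyl]oxy}methyl)phenyl]-3,4-dihydro-2H-chromen-3-ol (all-cis)
Conditions: RuCl(p-cymene)[(S,S)-TsDPEN] (cat.), HCO2H/Et3N (5:2), DMF, 40 °C
Reagents that add atoms: none
Why: Noyori–Ikariya asymmetric transfer hydrogenation under dynamic kinetic resolution: both α-carbons of 20 epimerise through the enols in the amine/formic acid medium faster than the ketone is reduced, and the Ru–H should reduce only the matched 2,4-cis enantiomer from the face opposite both α-aryl groups (the cis sense typical of α-aryl cyclic ketones), which fixes C2 as R and C4 as S and gives C3 as R, a C3 configuration that is corrected in steps 14 and 15.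

**Step 14**
Reactants: 21 the all-cis alcohol
Product: 22 (2S)-7-(benzyloxy)-2-[3,4-bis(benzyloxy)phenyl]-4-[2,3,4-tris(benzyloxy)-6-({[tert-butyl(diphenyl)silyl]oxy}methyl)phenyl]-2H-chromene
Conditions: Martin sulfurane, CH2Cl2, 0 °C → rt, dark
Reagents that add atoms: none
Why: E2 dehydration through the alkoxysulfonium of Martin's sulfurane: the axial C3 oxygen of the all-cis alcohol is antiperiplanar to the doubly benzylic axial H4, so the conjugated C3=C4 alkene should form while C2 is untouched (its descriptor becomes S only through the priority change); light is excluded because 2H-chromenes ring-open photochemically.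

**Step 15**
Reactants: 22 the (2S)-2H-chromene
Product: 24 (2R,3S,4S)-7-(benzyloxy)-2-[3,4-bis(benzyloxy)phenyl]-4-[2,3,4-tris(benzyloxy)-6-({[tert-butyl(diphenyl)silyl]oxy}methyl)phenyl]-3,4-dihydro-2H-chromen-3-ol (2,3-trans-3,4-trans), via C3-alkylborane 23 (not isolated)
Conditions: BH3·SMe2, THF, 0 °C → rt; then NaOH, H2O2, 0 °C
Reagents that add atoms: hydrogen peroxide OO
Why: Hydroboration–oxidation of a trisubstituted styrene-type alkene: borane adds syn, with boron at the less substituted C3 and from the face opposite the C2 aryl group, so boron and H4 end up trans to that aryl group and oxidation with retention gives the alcohol with C3 (S) and C4 (S) set by C2, the oxygen trans to both aryl groups.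

**Step 16**
Reactants: 24 the 2,3-trans-3,4-trans alcohol
Product: 25 (2R,3S,4S)-3,7-bis(benzyloxy)-2-[3,4-bis(benzyloxy)phenyl]-4-[2,3,4-tris(benzyloxy)-6-({[tert-butyl(diphenyl)silyl]oxy}methyl)phenyl]-3,4-dihydro-2H-chromene
Conditions: NaH, BnBr, Bu4NI (cat.), DMF, 0 °C → rt
Reagents that add atoms: benzyl bromide BrCc1ccccc1
Why: Williamson etherification protects the C3 hydroxyl, which would otherwise add in a 6-exo oxa-Michael fashion to the enone of the later chalcone, and the benzyl group leaves in the final hydrogenolysis.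

**Step 17**
Reactants: 25 the C3 benzyl ether
Product: 26 {3,4,5-tris(benzyloxy)-2-[(2R,3S,4S)-3,7-bis(benzyloxy)-2-[3,4-bis(benzyloxy)phenyl]-3,4-dihydro-2H-chromen-4-yl]phenyl}methanol
Conditions: Bu4NF, THF, rt
Reagents that add atoms: none
Why: Fluoride cleaves the silyl ether selectively in the presence of benzyl ethers.

**Step 18**
Reactants: 26 the benzylic alcohol
Product: 27 3,4,5-tris(benzyloxy)-2-[(2R,3S,4S)-3,7-bis(benzyloxy)-2-[3,4-bis(benzyloxy)phenyl]-3,4-dihydro-2H-chromen-4-yl]benzaldehyde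
Conditions: Dess–Martin periodinane, CH2Cl2, rt
Reagents that add atoms: none
Why: Dess–Martin oxidation of the only free hydroxyl gives the aryl aldehyde under neutral conditions that leave the benzylic C2 and C4 positions alone.

**Step 19**
Reactants: 27 the aldehyde; 28 1-[4-(benzyloxy)-2-hydroxyphenyl]ethanone
Product: 29 (2E)-1-[4-(benzyloxy)-2-hydroxyphenyl]-3-{3,4,5-tris(benzyloxy)-2-[(2R,3S,4S)-3,7-bis(benzyloxy)-2-[3,4-bis(benzyloxy)phenyl]-3,4-dihydro-2H-chromen-4-yl]phenyl}prop-2-en-1-one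
Conditions: KOH, EtOH/THF, rt
Reagents that add atoms: none
Why: Claisen–Schmidt condensation of a non-enolisable aryl aldehyde with the acetophenone enolate gives the E-configured 2'-hydroxychalcone; the flavan stereocentres carry no acidic hydrogen under these conditions.

**Step 20**
Reactants: 29 the 2'-hydroxychalcone
Product: 30 7-(benzyloxy)-3-hydroxy-2-{3,4,5-tris(benzyloxy)-2-[(2R,3S,4S)-3,7-bis(benzyloxy)-2-[3,4-bis(benzyloxy)phenyl]-3,4-dihydro-2H-chromen-4-yl]phenyl}-4H-chromen-4-one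
Conditions: H2O2, NaOH, MeOH/THF, 0 °C → rt
Reagents that add atoms: hydrogen peroxide OO
Why: Algar–Flynn–Oyamada oxidative cyclisation converts a 2'-hydroxychalcone lacking a 6'-substituent into the flavonol, closing the pyranone ring.

**Step 21**
Reactants: 30 the octabenzyl flavonol
Product: 31 3,7-dihydroxy-2-{3,4,5-trihydroxy-2-[(2R,3S,4S)-2-(3,4-dihydroxyphenyl)-3,7-dihydroxy-3,4-dihydro-2H-chromen-4-yl]phenyl}-4H-chromen-4-one (target)
Conditions: H2 (1 atm), Pd(OH)2/C, degassed THF/MeOH, rt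
Reagents that add atoms: none
Why: Hydrogenolysis removes all eight benzyl ethers under mild conditions that should leave the flavonol double bond, the C2–O1 bond of the flavan and the three stereocentres intact.

**Compound list**

1 | 3-(benzyloxy)phenol | Oc1cccc(OCc2ccccc2)c1 | starting material
2 | 5-(benzyloxy)-2-iodophenol | Oc1cc(OCc2ccccc2)ccc1I | intermediate
3 | 3,4-bis(benzyloxy)benzaldehyde | O=Cc1ccc(OCc2ccccc2)c(OCc2ccccc2)c1 | starting material
4 | 1,2-bis(benzyloxy)-4-ethynylbenzene | C#Cc1ccc(OCc2ccccc2)c(OCc2ccccc2)c1 | intermediate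
5 | 5-(benzyloxy)-2-{[3,4-bis(benzyloxy)phenyl]ethynyl}phenol | Oc1cc(OCc2ccccc2)ccc1C#Cc1ccc(OCc2ccccc2)c(OCc2ccccc2)c1 | intermediate (not isolated)
6 | 6-(benzyloxy)-2-[3,4-bis(benzyloxy)phenyl]-1-benzofuran | c1c(-c2ccc(OCc3ccccc3)c(OCc3ccccc3)c2)oc2cc(OCc3ccccc3)ccc12 | intermediate
7 | 6-(benzyloxy)-2-[3,4-bis(benzyloxy)phenyl]-3-bromo-1-benzofuran | Brc1c(-c2ccc(OCc3ccccc3)c(OCc3ccccc3)c2)oc2cc(OCc3ccccc3)ccc12 | intermediate
8 | 3,4,5-tris(benzyloxy)benzaldehyde | O=Cc1cc(OCc2ccccc2)c(OCc2ccccc2)c(OCc2ccccc2)c1 | starting material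
9 | 3,4,5-tris(benzyloxy)-2-bromobenzaldehyde | O=Cc1cc(OCc2ccccc2)c(OCc2ccccc2)c(OCc2ccccc2)c1Br | intermediate
10 | [3,4,5-tris(benzyloxy)-2-bromophenyl]methanol | OCc1cc(OCc2ccccc2)c(OCc2ccccc2)c(OCc2ccccc2)c1Br | intermediate
11 | {[3,4,5-tris(benzyloxy)-2-bromobenzyl]oxy}(tert-butyl)diphenylsilane | CC(C)(C)[Si](c1ccccc1)(c1ccccc1)OCc1cc(OCc2ccccc2)c(OCc2ccccc2)c(OCc2ccccc2)c1Br | intermediate
12 | 2-[2,3,4-tris(benzyloxy)-6-({[tert-butyl(diphenyl)silyl]oxy}methyl)phenyl]-4,4,5,5-tetramethyl-1,3,2-dioxaborolane | CC(C)(C)[Si](c1ccccc1)(c1ccccc1)OCc1cc(OCc2ccccc2)c(OCc2ccccc2)c(OCc2ccccc2)c1B1OC(C)(C)C(C)(C)O1 | intermediate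
13 | 6-(benzyloxy)-2-[3,4-bis(benzyloxy)phenyl]-3-[2,3,4-tris(benzyloxy)-6-({[tert-butyl(diphenyl)silyl]oxy}methyl)phenyl]-1-benzofuran | CC(C)(C)[Si](c1ccccc1)(c1ccccc1)OCc1cc(OCc2ccccc2)c(OCc2ccccc2)c(OCc2ccccc2)c1-c1c(-c2ccc(OCc3ccccc3)c(OCc3ccccc3)c2)oc2cc(OCc3ccccc3)ccc12 | intermediate (key-step precursor)
14 | O-methylisourea hydrogen sulfate | COC(N)=N.OS(O)(=O)=O | starting material
15 | 3-chloro-3-methoxy-3H-diazirine | COC1(Cl)N=N1 | intermediate (key-step precursor)
16 | chloro(methoxy)carbene | CO[C]Cl | intermediate (not isolated)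
17 | 4-(benzyloxy)-1a-[3,4-bis(benzyloxy)phenyl]-1-chloro-1-methoxy-6b-[2,3,4-tris(benzyloxy)-6-({[tert-butyl(diphenyl)silyl]oxy}methyl)phenyl]-1a,6b-dihydro-1H-cyclopropa[b][1]benzofuran (racemic, both epimers at C1) | COC1(Cl)C2(c3ccc(OCc4ccccc4)c(OCc4ccccc4)c3)Oc3cc(OCc4ccccc4)ccc3C12c1c(OCc2ccccc2)c(OCc2ccccc2)c(OCc2ccccc2)cc1CO[Si](c1ccccc1)(c1ccccc1)C(C)(C)C | intermediate (not isolated)
18 | 7-(benzyloxy)-2-[3,4-bis(benzyloxy)phenyl]-3-methoxy-4-[2,3,4-tris(benzyloxy)-6-({[tert-butyl(diphenyl)silyl]oxy}methyl)phenyl]chromenylium chloride | COc1c(-c2ccc(OCc3ccccc3)c(OCc3ccccc3)c2)[o+]c2cc(OCc3ccccc3)ccc2c1-c1c(OCc2ccccc2)c(OCc2ccccc2)c(OCc2ccccc2)cc1CO[Si](c1ccccc1)(c1ccccc1)C(C)(C)C.[Cl-] | intermediate (key-step product)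
19 | (±)-7-(benzyloxy)-2-[3,4-bis(benzyloxy)phenyl]-3-methoxy-4-[2,3,4-tris(benzyloxy)-6-({[tert-butyl(diphenyl)silyl]oxy}methyl)phenyl]-2H-chromene | COC1=C(c2c(OCc3ccccc3)c(OCc3ccccc3)c(OCc3ccccc3)cc2CO[Si](c2ccccc2)(c2ccccc2)C(C)(C)C)c2ccc(OCc3ccccc3)cc2OC1c1ccc(OCc2ccccc2)c(OCc2ccccc2)c1 | intermediate (not isolated)
20 | (±)-7-(benzyloxy)-2-[3,4-bis(benzyloxy)phenyl]-4-[2,3,4-tris(benzyloxy)-6-({[tert-butyl(diphenyl)silyl]oxy}methyl)phenyl]chroman-3-one (2,4-cis/trans mixture) | O=C1C(c2c(OCc3ccccc3)c(OCc3ccccc3)c(OCc3ccccc3)cc2CO[Si](c2ccccc2)(c2ccccc2)C(C)(C)C)c2ccc(OCc3ccccc3)cc2OC1c1ccc(OCc2ccccc2)c(OCc2ccccc2)c1 | intermediate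
21 | (2R,3R,4S)-7-(benzyloxy)-2-[3,4-bis(benzyloxy)phenyl]-4-[2,3,4-tris(benzyloxy)-6-({[tert-butyl(diphenyl)silyl]oxy}methyl)phenyl]-3,4-dihydro-2H-chromen-3-ol | CC(C)(C)[Si](c4ccccc4)(c4ccccc4)OCc1cc(OCc4ccccc4)c(OCc4ccccc4)c(OCc4ccccc4)c1[C@@H]2c3ccc(OCc4ccccc4)cc3O[C@H](c3ccc(OCc4ccccc4)c(OCc4ccccc4)c3)[C@@H]2O | intermediate
22 | (2S)-7-(benzyloxy)-2-[3,4-bis(benzyloxy)phenyl]-4-[2,3,4-tris(benzyloxy)-6-({[tert-butyl(diphenyl)silyl]oxy}methyl)phenyl]-2H-chromene | CC(C)(C)[Si](c4ccccc4)(c4ccccc4)OCc1cc(OCc4ccccc4)c(OCc4ccccc4)c(OCc4ccccc4)c1C2=C[C@@H](c3ccc(OCc4ccccc4)c(OCc4ccccc4)c3)Oc3cc(OCc4ccccc4)ccc23 | intermediate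
23 | [(2S,3S,4S)-7-(benzyloxy)-2-[3,4-bis(benzyloxy)phenyl]-4-[2,3,4-tris(benzyloxy)-6-({[tert-butyl(diphenyl)silyl]oxy}methyl)phenyl]-3,4-dihydro-2H-chromen-3-yl]borane (boron trans to both aryl groups) | CC(C)(C)[Si](c4ccccc4)(c4ccccc4)OCc1cc(OCc4ccccc4)c(OCc4ccccc4)c(OCc4ccccc4)c1[C@@H]2c3ccc(OCc4ccccc4)cc3O[C@H](c3ccc(OCc4ccccc4)c(OCc4ccccc4)c3)[C@H]2B | intermediate (not isolated)
24 | (2R,3S,4S)-7-(benzyloxy)-2-[3,4-bis(benzyloxy)phenyl]-4-[2,3,4-tris(benzyloxy)-6-({[tert-butyl(diphenyl)silyl]oxy}methyl)phenyl]-3,4-dihydro-2H-chromen-3-ol | CC(C)(C)[Si](c4ccccc4)(c4ccccc4)OCc1cc(OCc4ccccc4)c(OCc4ccccc4)c(OCc4ccccc4)c1[C@@H]2c3ccc(OCc4ccccc4)cc3O[C@H](c3ccc(OCc4ccccc4)c(OCc4ccccc4)c3)[C@H]2O | intermediate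
25 | (2R,3S,4S)-3,7-bis(benzyloxy)-2-[3,4-bis(benzyloxy)phenyl]-4-[2,3,4-tris(benzyloxy)-6-({[tert-butyl(diphenyl)silyl]oxy}methyl)phenyl]-3,4-dihydro-2H-chromene | CC(C)(C)[Si](c4ccccc4)(c4ccccc4)OCc1cc(OCc4ccccc4)c(OCc4ccccc4)c(OCc4ccccc4)c1[C@@H]2c3ccc(OCc4ccccc4)cc3O[C@H](c3ccc(OCc4ccccc4)c(OCc4ccccc4)c3)[C@H]2OCc4ccccc4 | intermediate
26 | {3,4,5-tris(benzyloxy)-2-[(2R,3S,4S)-3,7-bis(benzyloxy)-2-[3,4-bis(benzyloxy)phenyl]-3,4-dihydro-2H-chromen-4-yl]phenyl}methanol | OCc1cc(OCc4ccccc4)c(OCc4ccccc4)c(OCc4ccccc4)c1[C@@H]2c3ccc(OCc4ccccc4)cc3O[C@H](c3ccc(OCc4ccccc4)c(OCc4ccccc4)c3)[C@H]2OCc4ccccc4 | intermediate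
27 | 3,4,5-tris(benzyloxy)-2-[(2R,3S,4S)-3,7-bis(benzyloxy)-2-[3,4-bis(benzyloxy)phenyl]-3,4-dihydro-2H-chromen-4-yl]benzaldehyde | O=Cc1cc(OCc4ccccc4)c(OCc4ccccc4)c(OCc4ccccc4)c1[C@@H]2c3ccc(OCc4ccccc4)cc3O[C@H](c3ccc(OCc4ccccc4)c(OCc4ccccc4)c3)[C@H]2OCc4ccccc4 | intermediate
28 | 1-[4-(benzyloxy)-2-hydroxyphenyl]ethanone | CC(=O)c1ccc(OCc2ccccc2)cc1O | starting material
29 | (2E)-1-[4-(benzyloxy)-2-hydroxyphenyl]-3-{3,4,5-tris(benzyloxy)-2-[(2R,3S,4S)-3,7-bis(benzyloxy)-2-[3,4-bis(benzyloxy)phenyl]-3,4-dihydro-2H-chromen-4-yl]phenyl}prop-2-en-1-one | O=C(/C=C/c1cc(OCc4ccccc4)c(OCc4ccccc4)c(OCc4ccccc4)c1[C@@H]2c3ccc(OCc4ccccc4)cc3O[C@H](c3ccc(OCc4ccccc4)c(OCc4ccccc4)c3)[C@H]2OCc4ccccc4)c1ccc(OCc2ccccc2)cc1O | intermediate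
30 | 7-(benzyloxy)-3-hydroxy-2-{3,4,5-tris(benzyloxy)-2-[(2R,3S,4S)-3,7-bis(benzyloxy)-2-[3,4-bis(benzyloxy)phenyl]-3,4-dihydro-2H-chromen-4-yl]phenyl}-4H-chromen-4-one | O=c1c(O)c(-c2cc(OCc4ccccc4)c(OCc4ccccc4)c(OCc4ccccc4)c2[C@@H]2c3ccc(OCc4ccccc4)cc3O[C@H](c3ccc(OCc4ccccc4)c(OCc4ccccc4)c3)[C@H]2OCc4ccccc4)oc2cc(OCc4ccccc4)ccc12 | intermediate
31 | 3,7-dihydroxy-2-{3,4,5-trihydroxy-2-[(2R,3S,4S)-2-(3,4-dihydroxyphenyl)-3,7-dihydroxy-3,4-dihydro-2H-chromen-4-yl]phenyl}-4H-chromen-4-one | O=c1c(O)c(-c2cc(O)c(O)c(O)c2[C@@H]2c3ccc(O)cc3O[C@H](c3ccc(O)c(O)c3)[C@H]2O)oc2cc(O)ccc12 | target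

**Step count**
Total: 21 steps. Longest linear sequence: 16 steps (steps 5–9 and 11–21, from 8 to 31).

**Steps most likely to fail**

1. Step 11 (proposed new method). The carbene may dimerise, form azine or fragment faster than it adds to the hindered, tetrasubstituted and partly aromatic C2=C3 bond, or the cyclopropane may not ionise cleanly.
Fallback by known chemistry, setting out from 11 and coming back at 22: 7-hydroxy-4H-chromen-4-one would be benzylated (BnBr, K2CO3, DMF) to 7-(benzyloxy)-4H-chromen-4-one F1. Conjugate addition of 3,4-bis(benzyloxy)phenylboronic acid under Pd(OCOCF3)2/t-BuPyOx catalysis (ligand antipode chosen for the 2S product) would give (2S)-7-(benzyloxy)-2-[3,4-bis(benzyloxy)phenyl]-2,3-dihydro-4H-chromen-4-one F2. Bromide 11 would be converted by n-BuLi (THF, −78 °C) into the aryllithium F3, which should add to the ketone of F2 to give the tertiary 4-arylchroman-4-ol F4. Mild acid-catalysed dehydration (PPTS, toluene, 60 °C) would then give chromene 22, and steps 15 to 21 follow unchanged.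

2. Step 13. The catalyst may discriminate poorly between the two α-branched flanks of the ketone (low enantioselectivity), or epimerisation at the hindered C4 may be too slow for the resolution to be dynamic.
Fallback, setting out from 20 and coming back at 21: classical resolution instead of asymmetric catalysis. LiBH(s-Bu)3 (THF, −78 °C) should reduce 20 from the face opposite the aryl groups to the racemic all-cis alcohol F5. Esterification with (S)-2-methoxy-2-phenylacetic acid (DCC, DMAP) and separation of the diastereomers on silica would give the ester of the (2R,3R,4S) alcohol F6. Methanolysis (K2CO3, MeOH) returns 21.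

3. Step 14. Elimination could run towards C2 instead of C4, or the 2H-chromene could lose its C2 configuration by light- or heat-induced electrocyclic ring opening to the o-quinone methide or by a base-mediated 1,3-hydrogen shift.
Fallback, setting out from 21 and coming back at 24: inversion at C3 by substitution in place of elimination/hydroboration. Mitsunobu reaction of 21 with 4-nitrobenzoic acid (PPh3, DIAD, toluene) would give the inverted 4-nitrobenzoate F7, and methanolysis (K2CO3, MeOH/THF) gives 24.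

**Further compounds**

F1 | step 11 | 7-(benzyloxy)-4H-chromen-4-one | O=c1ccoc2cc(OCc3ccccc3)ccc12
F2 | step 11 | (2S)-7-(benzyloxy)-2-[3,4-bis(benzyloxy)phenyl]-2,3-dihydro-4H-chromen-4-one | O=C1C[C@@H](c2ccc(OCc3ccccc3)c(OCc3ccccc3)c2)Oc2cc(OCc3ccccc3)ccc12
F3 | step 11 | [2,3,4-tris(benzyloxy)-6-({[tert-butyl(diphenyl)silyl]oxy}methyl)phenyl]lithium | [Li]c1c(CO[Si](c2ccccc2)(c2ccccc2)C(C)(C)C)cc(OCc2ccccc2)c(OCc2ccccc2)c1OCc1ccccc1
F4 | step 11 | (2S,4RS)-7-(benzyloxy)-2-[3,4-bis(benzyloxy)phenyl]-4-[2,3,4-tris(benzyloxy)-6-({[tert-butyl(diphenyl)silyl]oxy}methyl)phenyl]-3,4-dihydro-2H-chromen-4-ol | OC1(c2c(OCc3ccccc3)c(OCc3ccccc3)c(OCc3ccccc3)cc2CO[Si](c2ccccc2)(c2ccccc2)C(C)(C)C)C[C@@H](c2ccc(OCc3ccccc3)c(OCc3ccccc3)c2)Oc2cc(OCc3ccccc3)ccc12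
F5 | step 13 | (2RS,3RS,4SR)-7-(benzyloxy)-2-[3,4-bis(benzyloxy)phenyl]-4-[2,3,4-tris(benzyloxy)-6-({[tert-butyl(diphenyl)silyl]oxy}methyl)phenyl]-3,4-dihydro-2H-chromen-3-ol (racemic all-cis) | CC(C)(C)[Si](c4ccccc4)(c4ccccc4)OCc1cc(OCc4ccccc4)c(OCc4ccccc4)c(OCc4ccccc4)c1C2c3ccc(OCc4ccccc4)cc3OC(c3ccc(OCc4ccccc4)c(OCc4ccccc4)c3)C2O
F6 | step 13 | (2R,3R,4S)-7-(benzyloxy)-2-[3,4-bis(benzyloxy)phenyl]-4-[2,3,4-tris(benzyloxy)-6-({[tert-butyl(diphenyl)silyl]oxy}methyl)phenyl]-3,4-dihydro-2H-chromen-3-yl (2S)-methoxy(phenyl)acetate | CC(C)(C)[Si](c4ccccc4)(c4ccccc4)OCc1cc(OCc4ccccc4)c(OCc4ccccc4)c(OCc4ccccc4)c1[C@@H]2c3ccc(OCc4ccccc4)cc3O[C@H](c3ccc(OCc4ccccc4)c(OCc4ccccc4)c3)[C@@H]2OC(=O)[C@@H](OC)c4ccccc4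
F7 | step 14 | (2R,3S,4S)-7-(benzyloxy)-2-[3,4-bis(benzyloxy)phenyl]-4-[2,3,4-tris(benzyloxy)-6-({[tert-butyl(diphenyl)silyl]oxy}methyl)phenyl]-3,4-dihydro-2H-chromen-3-yl 4-nitrobenzoate | CC(C)(C)[Si](c4ccccc4)(c4ccccc4)OCc1cc(OCc4ccccc4)c(OCc4ccccc4)c(OCc4ccccc4)c1[C@@H]2c3ccc(OCc4ccccc4)cc3O[C@H](c3ccc(OCc4ccccc4)c(OCc4ccccc4)c3)[C@H]2OC(=O)c4ccc(cc4)[N+](=O)[O-]
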